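**Assumptions (remarks on the chemistry)**
- Eudesmane numbering is used. "C14 face" means the face of the decalin that carries C14, O1 and O2; "H5 face" means the face that carries H5, the C7 isopropenyl group and O9. The target is read as (1R,2S,5R,7S,9S,10S).
- The sense in which the spiro acetal steers the cycloaddition is taken from a conformational model (addition anti to the isopropyl-bearing carbon of the acetal) and would have to be confirmed on adduct 21.

## Structural features

The target is a trans-fused decalin of the eudesmane type. Ring A (C1–C5, C10) is a cyclohexene with the C3=C4 double bond and the C15 methyl group on C4. Ring B (C5–C10) is saturated and carries an isopropenyl group at C7. There are six stereocentres: C1, C2 and the quaternary C10 are contiguous and have O1, O2 and C14 on one face, while H5, O9 and the C7 substituent lie on the other face, so that the C7 and C9 substituents are both axial on ring B. Four oxygen functions are present in three states: a tiglate on the hindered C1 hydroxyl, acetates on the allylic, pseudoaxial C2 oxygen and on the axial, neopentyl C9 oxygen, and a free primary neopentyl alcohol at C14. The fragile points are acyl migration between the cis-vicinal O1/O2 pair and between O1 and O14, ionisation of the allylic C2 acetate, and the acid-sensitive isopropenyl group. The real difficulty is the quaternary C10 with its hydroxymethyl group inside the all-cis O1/O2/C14 array, together with the differentiation of four hydroxyl groups. The key step exploits the C1–O bond cis to C14 on adjacent carbons, with the C2 oxygen allylic to C3=C4 next to the ring-fusion C5–H. This is the retron of a [4+2] between a 1-oxy-3-methyldiene (C2–C5) and a C1=C10 dienophile whose O1 and C14 are tied into a 1,3-dioxin-4-one, made intramolecular by the C6–C9 tether whose C9 ketone later serves C7 and C9.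

## Logic of the disconnections

**35 to 34 to 32.** The O14–Si bond and the acyl C–O bond of the C1 tiglate are cut. The tiglate is the only ester that differs from the others, so it is put on last, on the one free secondary hydroxyl, while C14 is silylated. This leaves 32, which carries only acetates and one silyl ether. The forward steps must acylate a hindered alcohol without acetyl migration from O2, and must remove silicon without forming an alkoxide that could pull the tiglate from O1 to O14.

**32 to 29 to 28.** The two acetyl C–O bonds (O2, O9) and the O14–Si bond are cut. The cis-1,2-diol is differentiated through a cyclic orthoacetate, whose hydrolysis leaves the ester on the pseudoaxial O2 and frees the equatorial O1. The gain is tetraol 28, free of protecting groups. The demands are primary-selective silylation, acetylation of the very hindered 9-OH while the orthoester is in place, and regioselective opening.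

**28 to 26.** Retrosynthetically C9 is returned to the ketone, C14 to the lactone carbonyl, and O1/C14 are re-closed in the dioxanone; the C2 oxygen regains its spectator acetate. C14 can only reach the alcohol level by hydride, which no acetate survives, so all oxygens are unmasked in one operation while no ester of the target is present; the auxiliary acetal leaves in the same step. The gain is one stereocentre fewer and O1/C14 locked. The demand is hydride delivery to C9 from the C14 face.

**26 to 23 and 24.** The C7–C11 bond is cut. C7 is the β-carbon of an enone, and axial conjugate addition anti to the axial C14 sets it. The gain is loss of the isopropenyl group and of the C7 stereocentre. The cuprate must leave the allylic acetate and the lactone alone.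

**23 to 21.** The C7=C8 unsaturation is removed. Because C10 is quaternary the ketone enolises in one direction only, so the dehydrogenation is regiochemically unambiguous; it must be run without strong base.

**21 to 20 (key step).** The C1–C2 and C5–C10 bonds are cut. Both rings and four stereocentres fall away and an open-chain precursor remains whose only stereocentres are those of the acetal. The forward step needs an (E,E)-diene, the lactone-endo/tether-exo orientation and attack on one face. Because no metal can bridge the C9 and C14 carbonyl oxygens in the reacting conformer, the facial control is placed in the acetal of the precursor and not in a chelating catalyst.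

**20 to 19 to 6 and 17.** The C9–C10 bond is cut (alkenyl-metal addition to an aldehyde, then oxidation). This joins the heterocycle and the dienyl chain convergently, and the doubly activated alkene appears only in the last step before the cycloaddition. The organometallic must spare the enol acetate.

**17 to 16 to 14.** The C9 oxygen is traced back to a terminal alkene (anti-Markovnikov hydroboration, then oxidation to the aldehyde). The hydroboration must touch only the monosubstituted alkene, and the oxidative work-up must not cleave the enol ester.

**14 to 13 to 9 and 10.** The enol C2–O bond (from C–B) and the C2=C3 double bond (boron–Wittig) are cut. Both diene geometries must be fixed before the cycloaddition; enolisation of an enal would leave open whether CH2 or CH3 is deprotonated and with which geometry. The gain is the simple enal 9. The C–B to C–O exchange must retain geometry.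

**9 to 7 and 8.** The C4=C5 double bond is cut (Wittig with a stabilised ylide), which sets the (E)-trisubstituted alkene from two commercial compounds.

**6 to 5 to 3 and 4; 3 to 1.** The C10–I bond, then the two acetal C–O bonds (hetero-[4+2] of a ketene released from 3 with the chiral ketone 4), then the exocyclic carbon of 3 (the future C1) are cut. The spiro epimers must be separated.

## Other disconnections considered

**Alternative 1:** The cut is through C5–C6 and C9–C10, building ring B on an arene-derived ring A. In the forward sense the quinone A1 reacts at its ester-bearing double bond with the silyloxydiene A2 to give the endo, cis-fused adduct A3.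
- In its favour: the reaction is convergent and both partners are made in very few steps. The pairing is electronically matched (the oxygenated diene terminus bonds to the ester-bearing C10), whereas in the chosen plan the tether forces the acetoxy terminus onto the electrophilic C1; on this point alternative 1 is the better. The ring carbonyl and the ester carbonyl of A1 can converge on one metal, so catalyst control of the absolute sense is realistic, which is also better than an auxiliary. C9 arrives oxygenated with the right configuration, where the chosen plan needs a reduction.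
- Against it here: ring A arrives as an enedione with C2 as an enol ether. The C15 methyl and the C3=C4 alkene, the C1 carbinol, an sp3 C2 carbinol cis to O1 and the reduction of C14 all remain to be done. Ring B holds only an isolated C7=C8 alkene, with no carbonyl to steer an axial isopropenyl group to C7. C5 must be epimerised to the trans fusion through the C4 ketone before that ketone is used up.
- Comparison: A3 fixes C9 and C10; 21 fixes C1, C2, C5 and C10 and leaves C7 and C9 addressable from one ketone. Mechanistically the intermolecular quinone cycloaddition is the safer reaction. In step economy alternative 1 reaches its key step sooner (better), but the redox and C–C work afterwards should outweigh the seven steps that follow 21.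

**Alternative 2:** The cut is through C5–C6 and C1–C10. In the forward sense MeAlCl2 activates the vinyl ketone of the open-chain compound A4 (silyl enol ether drawn as trimethylsilyl); the (E)-C5=C10 alkene attacks C6 and the C10 cation is trapped by C1 of the enol ether, giving the trans-fused decalin A5.
- In its favour: two rings and C1, C5, C7 and C10 come from one cascade. C14 is already a protected alcohol, so no late hydride step is needed and no ester has to be shed and re-installed; this protecting-group logic is better than in the chosen plan. The C7 acetyl group needs one methylenation to become isopropenyl, which is shorter than dehydrogenation plus cuprate.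
- Against it here: the C10 cation sits between two oxygenated carbons (C9, C14) and is inductively destabilised, so elimination or shifts can compete. A strong Lewis acid must coexist with a silyl enol ether. C9 emerges epimeric and must be inverted at a neopentyl centre. Ring A needs dehydrogenation and 1,2-reduction to reach the allylic C2 alcohol. A4 requires a defined trisubstituted alkene, a defined enol ether and two stereocentres.
- Comparison: the same ring-fusion centres are set, plus C7. The cationic cascade is less predictable than a concerted cycloaddition, so the chosen plan is better on mechanism. The way to A4 should be longer than the seven linear steps to 20. After the key step the two routes are about equal.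

**Alternative 3:** The cut is through C2–C3. In the forward sense zerovalent nickel inserts into the (Z)-alkenyl iodide of A6, the alkenyl group passes to chromium (CrCl2, catalytic NiCl2), and the alkenylchromium adds to the C2 aldehyde to close ring A as the cyclohexenol A7.
- In its favour: the closure is mild and tolerates acetate, silyl ether and p-methoxybenzyl ether. The four oxygens arrive differentiated exactly as the target needs them, so the endgame (acetylate O2, remove the benzyl ether, tigloylate, desilylate) is equal in length to steps 15–18 and safer, with no hydride step. The reliability of the ring closure itself is also better than that of the chosen cycloaddition.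
- Against it here: only one bond, one ring and one stereocentre are made, and the C2 configuration rests on 1,2-induction from the C1 ether, which does not assure the cis-diol. Ring B with C5, C7, C9, the quaternary C10 and C1, and the (Z)-iodoalkene, must all be built beforehand; the difficulty is moved upstream.
- Comparison: the strategic gain is smaller (one ring, one bond, one stereocentre against two, two, four), and the total step count should be clearly higher. The late stage is the more robust.

Key step: step 11

## Route

Step 1
Reactants: 1 2,2-dimethyl-1,3-dioxane-4,6-dione (Meldrum's acid)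
Product: 3 5-(hydroxymethylene)-2,2-dimethyl-1,3-dioxane-4,6-dione, via 5-(methoxymethylene) Meldrum's acid 2 (not isolated)
Conditions: HC(OMe)3, 85 °C; then 2 M HCl, rt
Reagents that add atoms: trimethyl orthoformate COC(OC)OC; water O
Why: Knoevenagel-type condensation of the active methylene with the orthoester, then hydrolysis of the vinylogous ester to the stable enol of the formyl compound; no stereocentre is formed.

Step 2
Reactants: 3 5-(hydroxymethylene)-2,2-dimethyl-1,3-dioxane-4,6-dione; 4 (−)-menthone
Product: 5 (1R,2S,5R)-2-isopropyl-5-methylspiro[cyclohexane-1,2'-[1,3]dioxin]-4'-one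
Conditions: 4 (3 equiv), toluene, 110 °C; chromatography
Reagents that add atoms: none
Why: On heating, 3 loses acetone and CO2 to a formylketene that the ketone carbonyl of 4 traps in a hetero-[4+2] cycloaddition, the standard entry to 6-unsubstituted 1,3-dioxin-4-ones. The spiro carbon forms as both epimers, which are separable diastereomers; the epimer with the enol-ether oxygen axial on the cyclohexane chair is kept, and the other can be recycled by thermolysis in the presence of 4.

Step 3
Reactants: 5 (1R,2S,5R)-2-isopropyl-5-methylspiro[cyclohexane-1,2'-[1,3]dioxin]-4'-one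
Product: 6 (1R,2S,5R)-5'-iodo-2-isopropyl-5-methylspiro[cyclohexane-1,2'-[1,3]dioxin]-4'-one
Conditions: NIS, AcOH, rt, dark
Reagents that add atoms: N-iodosuccinimide O=C1CCC(=O)N1I
Why: Electrophilic iodination (addition–elimination) at the nucleophilic α-carbon of the push–pull enol ether, routine for dioxinones; the acetal is not touched.

Step 4
Reactants: 7 pent-4-enal; 8 2-(triphenylphosphoranylidene)propanal
Product: 9 (E)-2-methylhepta-2,6-dienal
Conditions: toluene, 80 °C
Reagents that add atoms: none
Why: Wittig olefination with a stabilised, α-branched ylide gives the (E)-trisubstituted enal; this fixes the later C4=C5 geometry.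

Step 5
Reactants: 9 (E)-2-methylhepta-2,6-dienal; 10 bis(4,4,5,5-tetramethyl-1,3,2-dioxaborolan-2-yl)methane
Product: 13 potassium trifluoro[(1E,3E)-3-methylocta-1,3,7-trien-1-yl]borate, via lithiated diborylmethane 11 (not isolated), via dienyl pinacol boronate 12 (not isolated)
Conditions: 10, lithium 2,2,6,6-tetramethylpiperidide, THF, 0 °C; then 9, −78 °C → rt; then KHF2, MeOH/H2O, rt
Reagents that add atoms: potassium hydrogen difluoride F.[F-].[K+]
Why: Boron–Wittig olefination: the α-boryl carbanion adds to the aldehyde and B–O syn-elimination gives the (E)-alkenyl boronate (the future C2=C3); exchange with KHF2 gives the bench-stable trifluoroborate with both diene geometries fixed.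

Step 6
Reactants: 13 potassium trifluoro[(1E,3E)-3-methylocta-1,3,7-trien-1-yl]borate
Product: 14 (1E,3E)-3-methylocta-1,3,7-trien-1-yl acetate
Conditions: AcOH (5 equiv), CuBr (10 mol %), DMAP (20 mol %), 4 Å MS, O2 (1 atm), MeCN, 40 °C
Reagents that add atoms: acetic acid CC(=O)O
Why: Copper-catalysed oxidative C–O coupling of an alkenyltrifluoroborate with a carboxylic acid (Chan–Lam type). Transmetallation and reductive elimination from trivalent copper retain the alkene geometry, so the (E)-enol acetate forms without any enolisation that could scramble regiochemistry or geometry.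

Step 7
Reactants: 14 (1E,3E)-3-methylocta-1,3,7-trien-1-yl acetate
Product: 16 (1E,3E)-8-hydroxy-3-methylocta-1,3-dien-1-yl acetate, via alkyl-9-BBN adduct 15 (not isolated)
Conditions: 9-BBN, THF, 0 °C → rt; then pH 7 phosphate buffer, 30% H2O2, 0 °C
Reagents that add atoms: hydrogen peroxide OO
Why: 9-BBN hydroborates the monosubstituted terminal alkene anti-Markovnikov far faster than the conjugated trisubstituted diene or the enol ester; buffered neutral oxidation avoids perhydrolysis of the enol acetate.

Step 8
Reactants: 16 (1E,3E)-8-hydroxy-3-methylocta-1,3-dien-1-yl acetate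
Product: 17 (1E,3E)-3-methyl-8-oxoocta-1,3-dien-1-yl acetate
Conditions: Dess–Martin periodinane, CH2Cl2, 0 °C → rt
Reagents that add atoms: none
Why: Dess–Martin oxidation of a primary alcohol under neutral, non-aqueous conditions; the dienyl acetate is inert.

Step 9
Reactants: 6 (1R,2S,5R)-5'-iodo-2-isopropyl-5-methylspiro[cyclohexane-1,2'-[1,3]dioxin]-4'-one; 17 (1E,3E)-3-methyl-8-oxoocta-1,3-dien-1-yl acetate
Product: 19 5'-[(5E,7E)-8-acetoxy-1-hydroxy-6-methylocta-5,7-dien-1-yl] spiro-menthone dioxinone (both C9 epimers), via alkenylmagnesium chloride 18 (not isolated)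
Conditions: 6, i-PrMgCl·LiCl, THF, −40 °C; then 17, −40 → −20 °C; aq. NH4Cl
Reagents that add atoms: none
Why: Iodine–magnesium exchange on the electron-poor alkenyl iodide gives a 5'-magnesiated dioxinone that cannot β-eliminate inside the ring; at low temperature it adds to the aldehyde faster than to the enol ester. The new C9 carbinol forms unselectively and is removed in step 10.

Step 10
Reactants: 19 5'-[(5E,7E)-8-acetoxy-1-hydroxy-6-methylocta-5,7-dien-1-yl] spiro-menthone dioxinone
Product: 20 (1R,2S,5R)-5'-[(5E,7E)-8-acetoxy-6-methylocta-5,7-dienoyl]-2-isopropyl-5-methylspiro[cyclohexane-1,2'-[1,3]dioxin]-4'-one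
Conditions: Dess–Martin periodinane, CH2Cl2, 0 °C → rt
Reagents that add atoms: none
Why: Dess–Martin oxidation of the secondary alcohol unveils the doubly activated dienophile under neutral conditions only at this point; both C9 epimers converge on the ketone.

Step 11
Reactants: 20 (1R,2S,5R)-5'-[(5E,7E)-8-acetoxy-6-methylocta-5,7-dienoyl]-2-isopropyl-5-methylspiro[cyclohexane-1,2'-[1,3]dioxin]-4'-one
Product: 21 trans-fused tricyclic keto dioxanone (2-acetoxy-1-hydroxy-9-oxoeudesm-3-en-14-oic acid as its spiro-menthone 1,3-dioxan-4-one; C1 C2 C5 C10 as in 35)
Conditions: Me2AlCl (0.3 equiv), CH2Cl2, −78 → −20 °C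
Reagents that add atoms: none
Why: A concerted, asynchronous intramolecular Diels–Alder reaction joins the (E,E)-1-acetoxy-3-methyldiene (C2–C5) to the dioxinone C1=C10 bond, accelerated by one-point coordination of Me2AlCl to the C9 ketone oxygen on the lone pair anti to C8. The closest known reaction types are Lewis-acid-promoted cyclisations of 1,7,9-decatrien-3-ones whose dienophile carries a second geminal carbonyl group, and cycloadditions to chiral spiro-dioxinones. Ring A closes as the six-membered ring of the [4+2] itself (bonds C1–C2 and C5–C10), and ring B closes as a six-membered chair through the four-atom tether C6–C9 in the fused mode, the bridged mode being out of reach. At C1 and C10 the dioxinone ring holds O1 and C14 cis, and they stay cis. At C2 and C5 the (E,E) geometry places the acetate and C6 outside, and the lactone-endo, tether-exo orientation puts both on the face of O1 and C14, which is the trans ring fusion; the lactone carbonyl is rigidly coplanar with the dienophile and takes the endo position, whereas the tether ketone must turn its oxygen toward C1–H to close the chair. For that reason the C9 and C14 carbonyl oxygens point apart in the transition state and cannot share one metal, so the Lewis acid serves only as a one-point activator and the absolute sense is laid into the substrate. The diene has to lie over the dioxinone ring, where a pseudoaxial acetal substituent would collide with it, so it adds to the face anti to the isopropyl-bearing carbon of the spiro-menthane, which for the (1R) spiro epimer is the face that leads to the configuration of 35. The tether enforces the regiochemistry against the electronic preference of the acetoxydiene, which is why low-temperature Lewis-acid activation is chosen over heating, which would also risk retro-[4+2] of the dioxinone.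

Step 12
Reactants: 21 trans-fused tricyclic keto dioxanone
Product: 23 Δ7-enone (2-acetoxy-1-hydroxy-9-oxoeudesma-3,7-dien-14-oic acid spiro-menthone dioxanone), via TMS enol ether 22 (not isolated)
Conditions: TMSOTf, Et3N, CH2Cl2, 0 °C; then Pd(OAc)2 (1.1 equiv), MeCN, rt
Reagents that add atoms: none
Why: Saegusa–Ito dehydrogenation: soft enolisation gives a single silyl enol ether (only C8 carries α-hydrogens, C10 is quaternary), and divalent palladium forms the oxa-π-allyl species that β-hydride eliminates to the enone. No amide base is used, so the acetate is safe.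

Step 13
Reactants: 23 Δ7-enone; 24 isopropenylmagnesium bromide
Product: 26 7-isopropenyl ketone (2-acetoxy-1-hydroxy-9-oxoeudesma-3,11-dien-14-oic acid spiro-menthone dioxanone; isopropenyl on the H5 face), via magnesium diisopropenylcuprate 25 (not isolated)
Conditions: 24 (2.2 equiv), CuBr·SMe2 (1.1 equiv), THF, −78 °C; then 23, −78 → −40 °C; aq. NH4Cl
Reagents that add atoms: none
Why: Cuprate conjugate addition to the cyclohexenone; the stereoelectronically preferred axial attack at C7, anti to the axial C14 carbonyl on C10, passes through a chair enolate and places the isopropenyl group on the H5 face. At −78 °C the cuprate should neither displace the hindered allylic acetate nor open the lactone.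

Step 14
Reactants: 26 7-isopropenyl ketone
Product: 28 eudesma-3,11-diene-1,2,9,14-tetraol (stereocentres as in 35), via 9-hydroxy dioxanone 27 (not isolated)
Conditions: LiBH(s-Bu)3, THF, −78 °C; then LiAlH4, −78 → 0 °C; aq. Rochelle salt
Reagents that add atoms: none
Why: The axial isopropenyl group at C7 blocks the axial trajectory at C9, so the bulky borohydride attacks equatorially from the C14 face and gives the axial 9-alcohol on the H5 face. LiAlH4 then reduces the acylal lactone to C14H2OH with release of O1 and of the auxiliary ketone, and cleaves the spectator acetate, so that C14 reaches the alcohol level while no ester of the target is present.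

Step 15
Reactants: 28 eudesma-3,11-diene-1,2,9,14-tetraol
Product: 29 14-O-TBS-eudesma-3,11-diene-1,2,9,14-tetraol (stereocentres as in 35)
Conditions: TBSCl (1.1 equiv), imidazole, DMF, 0 °C
Reagents that add atoms: tert-butyldimethylsilyl chloride CC(C)(C)[Si](C)(C)Cl
Why: Silylation with the bulky chlorosilane is selective for the only primary hydroxyl, neopentyl though it is, over three secondary ones.

Step 16
Reactants: 29 14-O-TBS-eudesma-3,11-diene-1,2,9,14-tetraol
Product: 32 2,9-di-O-acetyl-14-O-TBS-eudesma-3,11-diene-1,2,9,14-tetraol (1-OH free; stereocentres as in 35), via cyclic 1,2-orthoacetate 30 (not isolated), via orthoacetate 9-acetate 31 (not isolated)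
Conditions: MeC(OMe)3, PPTS (cat.), CH2Cl2, rt; then Et3N, Ac2O, DMAP, 40 °C; then 80% aq. AcOH, rt
Reagents that add atoms: trimethyl orthoacetate CC(OC)(OC)OC; acetic anhydride CC(=O)OC(C)=O; water O
Why: Only the cis-1,2-diol (O1 equatorial, O2 pseudoaxial) can form a cyclic orthoacetate, since O9 is anti to C14 and to O1; the hindered 9-OH is then acetylated under DMAP catalysis while the orthoester is base-stable. Mild acid opens the orthoester to the axial acetate and the equatorial alcohol, the usual stereoelectronic course for cis-diol orthoesters on six-membered rings.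

Step 17
Reactants: 32 2,9-di-O-acetyl-14-O-TBS-eudesma-3,11-diene-1,2,9,14-tetraol; 33 tigloyl chloride
Product: 34 2,9-di-O-acetyl-1-O-tigloyl-14-O-TBS-eudesma-3,11-diene-1,2,9,14-tetraol (stereocentres as in 35)
Conditions: 33, DMAP, pyridine, CH2Cl2, 0 → 40 °C
Reagents that add atoms: none
Why: DMAP-catalysed acylation of the one free, hindered secondary hydroxyl with the acid chloride; pyridine as a weak base should keep acetyl migration from O2 to O1 slow relative to acylation.

Step 18
Reactants: 34 2,9-di-O-acetyl-1-O-tigloyl-14-O-TBS-eudesma-3,11-diene-1,2,9,14-tetraol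
Product: 35 (1R,2S,5R,7S,9S,10S)-2,9-diacetoxy-14-hydroxyeudesma-3,11-dien-1-yl (E)-2-methylbut-2-enoate (CNP0267061.1)
Conditions: HF·pyridine, pyridine, THF, 0 °C → rt
Reagents that add atoms: none
Why: Acidic fluoride cleaves the primary silyl ether without generating an alkoxide, so the tiglate cannot move from O1 to O14 and the acetates stay in place.

## Compound list

1 | 2,2-dimethyl-1,3-dioxane-4,6-dione (Meldrum's acid) | CC1(C)OC(=O)CC(=O)O1 | starting material
2 | 5-(methoxymethylene)-2,2-dimethyl-1,3-dioxane-4,6-dione | COC=C1C(=O)OC(C)(C)OC1=O | intermediate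
3 | 5-(hydroxymethylene)-2,2-dimethyl-1,3-dioxane-4,6-dione | OC=C1C(=O)OC(C)(C)OC1=O | intermediate
4 | (−)-menthone, (2S,5R)-2-isopropyl-5-methylcyclohexanone | CC(C)[C@@H]1CC[C@@H](C)CC1=O | starting material
5 | (1R,2S,5R)-2-isopropyl-5-methylspiro[cyclohexane-1,2'-[1,3]dioxin]-4'-one (enol-ether oxygen axial on the cyclohexane) | C1=CO[C@]2(OC1=O)[C@H](C(C)C)CC[C@@H](C)C2 | intermediate
6 | (1R,2S,5R)-5'-iodo-2-isopropyl-5-methylspiro[cyclohexane-1,2'-[1,3]dioxin]-4'-one | IC1=CO[C@]2(OC1=O)[C@H](C(C)C)CC[C@@H](C)C2 | intermediate
7 | pent-4-enal | C=CCCC=O | starting material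
8 | 2-(triphenylphosphoranylidene)propanal | CC(C=O)=P(c1ccccc1)(c1ccccc1)c1ccccc1 | starting material
9 | (E)-2-methylhepta-2,6-dienal | C=CCC/C=C(\C)C=O | intermediate
10 | bis(4,4,5,5-tetramethyl-1,3,2-dioxaborolan-2-yl)methane | CC1(C)OB(CB2OC(C)(C)C(C)(C)O2)OC1(C)C | starting material
11 | lithio-bis(4,4,5,5-tetramethyl-1,3,2-dioxaborolan-2-yl)methane | [Li]C(B1OC(C)(C)C(C)(C)O1)B1OC(C)(C)C(C)(C)O1 | intermediate
12 | 4,4,5,5-tetramethyl-2-[(1E,3E)-3-methylocta-1,3,7-trien-1-yl]-1,3,2-dioxaborolane | C=CCC/C=C(C)/C=C/B1OC(C)(C)C(C)(C)O1 | intermediate
13 | potassium trifluoro[(1E,3E)-3-methylocta-1,3,7-trien-1-yl]borate | [K+].C=CCC/C=C(C)/C=C/[B-](F)(F)F | intermediate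
14 | (1E,3E)-3-methylocta-1,3,7-trien-1-yl acetate | C=CCC/C=C(C)/C=C/OC(C)=O | intermediate
15 | (1E,3E)-8-(9-borabicyclo[3.3.1]nonan-9-yl)-3-methylocta-1,3-dien-1-yl acetate | CC(=O)O/C=C/C(C)=C/CCCCB1C2CCCC1CCC2 | intermediate
16 | (1E,3E)-8-hydroxy-3-methylocta-1,3-dien-1-yl acetate | CC(=O)O/C=C/C(C)=C/CCCCO | intermediate
17 | (1E,3E)-3-methyl-8-oxoocta-1,3-dien-1-yl acetate | CC(=O)O/C=C/C(C)=C/CCCC=O | intermediate
18 | 5'-(chloromagnesio) derivative of 5 | Cl[Mg]C1=CO[C@]2(OC1=O)[C@H](C(C)C)CC[C@@H](C)C2 | intermediate
19 | (1R,2S,5R)-5'-[(5E,7E)-8-acetoxy-1-hydroxy-6-methylocta-5,7-dien-1-yl]-2-isopropyl-5-methylspiro[cyclohexane-1,2'-[1,3]dioxin]-4'-one, both carbinol epimers | CC(=O)O/C=C/C(C)=C/CCCC(O)C1=CO[C@]2(OC1=O)[C@H](C(C)C)CC[C@@H](C)C2 | intermediate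
20 | (1R,2S,5R)-5'-[(5E,7E)-8-acetoxy-6-methylocta-5,7-dienoyl]-2-isopropyl-5-methylspiro[cyclohexane-1,2'-[1,3]dioxin]-4'-one (cycloaddition precursor) | CC(=O)O/C=C/C(C)=C/CCCC(=O)C1=CO[C@]2(OC1=O)[C@H](C(C)C)CC[C@@H](C)C2 | intermediate
21 | trans-fused tricyclic keto dioxanone: 2-acetoxy-1-hydroxy-9-oxoeudesm-3-en-14-oic acid as its spiro-menthone 1,3-dioxan-4-one; O1, 2-OAc and C14 on one face, H5 on the other | C1CC(=O)[C@@]2(C(=O)O[C@@]4(O3)[C@H](C(C)C)CC[C@@H](C)C4)[C@H](C1)C(C)=C[C@H](OC(C)=O)[C@@H]23 | intermediate
22 | 9-(trimethylsilyloxy)-Δ8 enol ether of 21 | C1C=C(O[Si](C)(C)C)[C@@]2(C(=O)O[C@@]4(O3)[C@H](C(C)C)CC[C@@H](C)C4)[C@H](C1)C(C)=C[C@H](OC(C)=O)[C@@H]23 | intermediate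
23 | Δ7-enone: 2-acetoxy-1-hydroxy-9-oxoeudesma-3,7-dien-14-oic acid spiro-menthone dioxanone | C1=CC(=O)[C@@]2(C(=O)O[C@@]4(O3)[C@H](C(C)C)CC[C@@H](C)C4)[C@H](C1)C(C)=C[C@H](OC(C)=O)[C@@H]23 | intermediate
24 | isopropenylmagnesium bromide | C=C(C)[Mg]Br | starting material
25 | bromomagnesium diisopropenylcuprate | C=C(C)[Cu-]C(C)=C.[Mg+]Br | intermediate
26 | 2-acetoxy-1-hydroxy-9-oxoeudesma-3,11-dien-14-oic acid spiro-menthone dioxanone, 7-isopropenyl on the H5 face | C=C(C)[C@@H]1CC(=O)[C@@]2(C(=O)O[C@@]4(O3)[C@H](C(C)C)CC[C@@H](C)C4)[C@H](C1)C(C)=C[C@H](OC(C)=O)[C@@H]23 | intermediate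
27 | 9-hydroxy analogue of 26, 9-OH axial on the H5 face | C=C(C)[C@@H]1C[C@H](O)[C@@]2(C(=O)O[C@@]4(O3)[C@H](C(C)C)CC[C@@H](C)C4)[C@H](C1)C(C)=C[C@H](OC(C)=O)[C@@H]23 | intermediate
28 | (1R,2S,5R,7S,9S,10S)-eudesma-3,11-diene-1,2,9,14-tetraol | C=C(C)[C@@H]1C[C@H](O)[C@@]2(CO)[C@H](C1)C(C)=C[C@H](O)[C@@H]2O | intermediate
29 | 14-O-(tert-butyldimethylsilyl) ether of 28 | C=C(C)[C@@H]1C[C@H](O)[C@@]2(CO[Si](C)(C)C(C)(C)C)[C@H](C1)C(C)=C[C@H](O)[C@@H]2O | intermediate
30 | 1,2-O-(1-methoxyethylidene) cyclic orthoacetate of 29 (orthoester carbon as a mixture) | C=C(C)[C@@H]1C[C@H](O)[C@@]2(CO[Si](C)(C)C(C)(C)C)[C@H](C1)C(C)=C[C@H](O3)[C@@H]2OC3(C)OC | intermediate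
31 | 9-O-acetate of 30 | C=C(C)[C@@H]1C[C@H](OC(C)=O)[C@@]2(CO[Si](C)(C)C(C)(C)C)[C@H](C1)C(C)=C[C@H](O3)[C@@H]2OC3(C)OC | intermediate
32 | 2,9-di-O-acetyl-14-O-(tert-butyldimethylsilyl)eudesma-3,11-diene-1,2,9,14-tetraol, 1-OH free, stereocentres arranged as in 35 | C=C(C)[C@@H]1C[C@H](OC(C)=O)[C@@]2(CO[Si](C)(C)C(C)(C)C)[C@H](C1)C(C)=C[C@H](OC(C)=O)[C@@H]2O | intermediate
33 | tigloyl chloride, (E)-2-methylbut-2-enoyl chloride | C/C=C(\C)C(Cl)=O | starting material
34 | 1-O-tigloyl derivative of 32 | C=C(C)[C@@H]1C[C@H](OC(C)=O)[C@@]2(CO[Si](C)(C)C(C)(C)C)[C@H](C1)C(C)=C[C@H](OC(C)=O)[C@@H]2OC(=O)/C(C)=C/C | intermediate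
35 | (1R,2S,5R,7S,9S,10S)-2,9-diacetoxy-14-hydroxyeudesma-3,11-dien-1-yl (E)-2-methylbut-2-enoate | C=C(C)[C@@H]1C[C@H](OC(C)=O)[C@@]2(CO)[C@H](C1)C(C)=C[C@H](OC(C)=O)[C@@H]2OC(=O)/C(C)=C/C | target

## Step count and least certain steps

Total step count: 18. Longest linear sequence: 15 steps (steps 4 to 18, from 7); the dioxinone branch (steps 1 to 3) joins at step 9.

**Step 11 (key step).** The most likely failure is competition from the tether-endo mode, in which the aluminium-bound ketone, the more basic carbonyl, takes the endo position and the ring fusion comes out cis. The facial model of the spiro acetal is also only qualitative, so the discrimination between the two faces may be eroded, and the Lewis acid may ionise the dienyl acetate. Fallback: the ketone is taken out of the cycloaddition. Carbinol 19 is silylated (TESCl, imidazole) to the triethylsilyl ether F1, in which the lactone is the only conjugated carbonyl and can only be endo. F1 is cyclised with a stoichiometric alkylaluminium chloride (Me2AlCl, CH2Cl2, −40 → 0 °C) to the silylated cycloadduct F2 (C9 epimers, both productive). F2 is desilylated (HF·pyridine) to the carbinol F3, and Dess–Martin oxidation of F3 returns to the route at 21.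

**Step 6.** Protodeboronation or oxidative homocoupling of the electron-rich dienylboron species may outrun C–O bond formation, or the geometry may be partly lost on copper. Fallback: the boronate 12 is isolated and not converted to 13. It is oxidised with retention (NaBO3·4H2O, THF/H2O); the dienol tautomerises to (E)-3-methylocta-3,7-dienal F4, in which the C4=C5 geometry is untouched and only the α-CH2 is acidic. F4 is deprotonated and O-acetylated at once (KN(SiMe3)2, THF, −78 °C; Ac2O). The enol geometry is then a mixture, and the (1E) isomer is separated to rejoin the route at 14.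

**Step 14.** Hydride may be delivered along the axial path if the C7 substituent screens it insufficiently, giving the equatorial C9 epimer; the transient β-alkoxy aldehyde formed during lactone reduction may also fragment by retro-aldol cleavage. Fallback: directed reduction. Enone 23 is treated with cuprate 25 and the enolate is trapped (TBSCl, HMPA) as the silyl enol ether F5. LiAlH4 then reduces lactone and acetate with the ketone masked, giving the triol silyl enol ether F6. HF·pyridine unmasks the 1,2,14-trihydroxy 9-ketone F7. Me4NBH(OAc)3 (MeCN/AcOH, −20 °C; Evans–Saksena reduction) delivers hydride intramolecularly from the boron bound to O14 or O1, that is from the C14 face, and returns to the route at 28.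

**Step 16.** The orthoester may open toward the equatorial acetate, since ring A is a half-chair and the axial preference may be weaker than in saturated rings, and acetylation of the very hindered axial 9-OH may be incomplete. Fallback: 1,3-diol protection in place of the orthoester. Tetraol 28 is converted with 4-methoxybenzaldehyde dimethyl acetal and PPTS into the 1,14-O-(4-methoxybenzylidene) acetal F8 (primary hydroxyl first, closure onto O1). F8 is acetylated (Ac2O, DMAP) to its 2,9-diacetate F9. F9 is hydrolysed (80% AcOH) to the 1,14-diol 2,9-diacetate F10, and primary-selective silylation (TBSCl, imidazole) returns to the route at 32.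

**Step 17.** Acetyl migration from O2 to the free O1 under the basic conditions may outpace the slow acylation of the hindered alcohol and give the regioisomeric ester pattern. Fallback: the tiglate is put on before any acetate exists. Triol 29 is heated with Bu2SnO (toluene, water removal) to the dibutylstannylene acetal F11 of the cis-diol. F11 is acylated at the equatorial oxygen with 33 at rt to the 1-O-tiglate 2,9-diol F12. Acetylation of both remaining hydroxyls (Ac2O, Et3N, DMAP) returns to the route at 34.

## Further compounds

F1 | step 11 | triethylsilyl ether of 19 | CC(=O)O/C=C/C(C)=C/CCCC(O[Si](CC)(CC)CC)C1=CO[C@]2(OC1=O)[C@H](C(C)C)CC[C@@H](C)C2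
F2 | step 11 | 9-(triethylsilyloxy) cycloadduct, trans-fused, C9 epimers | C1CC(O[Si](CC)(CC)CC)[C@@]2(C(=O)O[C@@]4(O3)[C@H](C(C)C)CC[C@@H](C)C4)[C@H](C1)C(C)=C[C@H](OC(C)=O)[C@@H]23
F3 | step 11 | 9-hydroxy cycloadduct, C9 epimers | C1CC(O)[C@@]2(C(=O)O[C@@]4(O3)[C@H](C(C)C)CC[C@@H](C)C4)[C@H](C1)C(C)=C[C@H](OC(C)=O)[C@@H]23
F4 | step 6 | (E)-3-methylocta-3,7-dienal | C=CCC/C=C(C)/CC=O
F5 | step 14 | 9-(tert-butyldimethylsilyloxy)-Δ8 enol ether of 26 | C=C(C)[C@@H]1C=C(O[Si](C)(C)C(C)(C)C)[C@@]2(C(=O)O[C@@]4(O3)[C@H](C(C)C)CC[C@@H](C)C4)[C@H](C1)C(C)=C[C@H](OC(C)=O)[C@@H]23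
F6 | step 14 | 9-(tert-butyldimethylsilyloxy)eudesma-3,8,11-triene-1,2,14-triol | C=C(C)[C@@H]1C=C(O[Si](C)(C)C(C)(C)C)[C@@]2(CO)[C@H](C1)C(C)=C[C@H](O)[C@@H]2O
F7 | step 14 | 1,2,14-trihydroxyeudesma-3,11-dien-9-one | C=C(C)[C@@H]1CC(=O)[C@@]2(CO)[C@H](C1)C(C)=C[C@H](O)[C@@H]2O
F8 | step 16 | 1,14-O-(4-methoxybenzylidene) acetal of 28 | C=C(C)[C@@H]1C[C@H](O)[C@@]2(COC(c4ccc(OC)cc4)O3)[C@H](C1)C(C)=C[C@H](O)[C@@H]23
F9 | step 16 | 2,9-diacetate of F8 | C=C(C)[C@@H]1C[C@H](OC(C)=O)[C@@]2(COC(c4ccc(OC)cc4)O3)[C@H](C1)C(C)=C[C@H](OC(C)=O)[C@@H]23
F10 | step 16 | 2,9-di-O-acetyleudesma-3,11-diene-1,2,9,14-tetraol | C=C(C)[C@@H]1C[C@H](OC(C)=O)[C@@]2(CO)[C@H](C1)C(C)=C[C@H](OC(C)=O)[C@@H]2O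
F11 | step 17 | 1,2-O-dibutylstannylene acetal of 29 | C=C(C)[C@@H]1C[C@H](O)[C@@]2(CO[Si](C)(C)C(C)(C)C)[C@H](C1)C(C)=C[C@H](O3)[C@@H]2O[Sn]3(CCCC)CCCC
F12 | step 17 | 1-O-tigloyl-14-O-(tert-butyldimethylsilyl)eudesma-3,11-diene-1,2,9,14-tetraol | C=C(C)[C@@H]1C[C@H](O)[C@@]2(CO[Si](C)(C)C(C)(C)C)[C@H](C1)C(C)=C[C@H](O)[C@@H]2OC(=O)/C(C)=C/C
A1 | alternative 1 | 2-methoxy-6-(methoxycarbonyl)-1,4-benzoquinone | COC1=CC(=O)C=C(C(=O)OC)C1=O
A2 | alternative 1 | (E)-1-(tert-butyldimethylsilyloxy)buta-1,3-diene | C=C/C=C/O[Si](C)(C)C(C)(C)C
A3 | alternative 1 | endo cis-fused quinone adduct | C1=C[C@H](O[Si](C)(C)C(C)(C)C)[C@@]2(C(=O)OC)[C@@H](C1)C(=O)C=C(OC)C2=O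
A4 | alternative 2 | open-chain vinyl ketone with (E)-C5=C10 alkene and (Z)-C1=C2 trimethylsilyl enol ether | CC(=O)C(=C)C[C@@H](O[Si](C(C)C)(C(C)C)C(C)C)/C(CO[Si](c1ccccc1)(c1ccccc1)C(C)(C)C)=C/[C@@H](C)C/C(O[Si](C)(C)C)=C/OCc1ccccc1
A5 | alternative 2 | trans-fused 7-acetyl-2-oxodecalin | CC(=O)[C@@H]1C[C@@H](O[Si](C(C)C)(C(C)C)C(C)C)[C@@]2(CO[Si](c3ccccc3)(c3ccccc3)C(C)(C)C)[C@H](C1)[C@@H](C)CC(=O)[C@@H]2OCc1ccccc1
A6 | alternative 3 | ring B aldehyde with (Z)-alkenyl iodide | C=C(C)[C@@H]1C[C@H](OC(C)=O)[C@@](CO[Si](C)(C)C(C)(C)C)([C@H](C1)/C(C)=C\I)[C@H](C=O)OCc1ccc(OC)cc1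
A7 | alternative 3 | bicyclic allylic alcohol | C=C(C)[C@@H]1C[C@H](OC(C)=O)[C@@]2(CO[Si](C)(C)C(C)(C)C)[C@H](C1)C(C)=C[C@H](O)[C@@H]2OCc1ccc(OC)cc1
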